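**Retrosynthetic overview**

1. Labels and feature: unit 1 is the 5-hydroxy-7-methoxyflavone (benzo ring A, pyranone ring C); ring B is the central phenol (C1' on C2 of unit 1, C4'–OH); unit 2 is the 5,7-dihydroxy-2-(4-hydroxyphenyl)chromone (benzo ring D, pyranone ring E, aryl ring F). The route rests on the fact that ring B is bonded through C3' to C3 of ring E, the carbon α to the C4 carbonyl, which is where an oxidative 1,2-aryl shift places the β-aryl group of a chalcone.
2. Late disconnections: five O-benzyl groups; ring C (O1–C2 of unit 1) by I2/DMSO cyclisation of a 2'-hydroxychalcone made from a ring B aldehyde and mono-benzylated 2',6'-dihydroxy-4'-methoxyacetophenone; the aldehyde from the ring B bromide by Pd-catalysed formylation.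
3. Early disconnections: C2(ring E)–ring F by aryl addition to the 4-silyloxybenzopyrylium ion of a 3-arylchromone, then DDQ; ring E and the C3–C3' bond by Tl(NO3)3 rearrangement and acid closure of a chalcone from dibenzylated phloroacetophenone and O-benzyl-5-bromosalicylaldehyde.
4. Ring order: rings A, B, D and F are bought as benzene rings; ring E is built first (step 4) and ring C last (step 10).

Key step: step 4

Remark: the target is drawn without axial chirality, so the C3–C3' biaryl axis is treated as freely rotating and the target as achiral; no stereocentre has to be set.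

**Route**

Step 1
Reactants: 1 1-(2,4,6-trihydroxyphenyl)ethan-1-one
Product: 2 1-[2,4-bis(benzyloxy)-6-hydroxyphenyl]ethan-1-one
Conditions: BnBr (2.1 equiv), K2CO3, DMF, rt
Reagents that add atoms: benzyl bromide, BrCc1ccccc1
Why: Williamson ether synthesis: once the para and one ortho hydroxyl are etherified, the last hydroxyl is locked in a hydrogen bond to the acetyl carbonyl and is far less nucleophilic, so two equivalents of benzyl bromide should stop at the dibenzyl ether.

Step 2
Reactants: 3 5-bromo-2-hydroxybenzaldehyde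
Product: 4 2-(benzyloxy)-5-bromobenzaldehyde
Conditions: BnBr, K2CO3, DMF, rt
Reagents that add atoms: benzyl bromide, BrCc1ccccc1
Why: Williamson ether synthesis on the phenoxide, with the aldehyde and the aryl bromide inert to carbonate base.

Step 3
Reactants: 2 1-[2,4-bis(benzyloxy)-6-hydroxyphenyl]ethan-1-one; 4 2-(benzyloxy)-5-bromobenzaldehyde
Product: 5 (E)-1-[2,4-bis(benzyloxy)-6-hydroxyphenyl]-3-[2-(benzyloxy)-5-bromophenyl]prop-2-en-1-one
Conditions: KOH (50% aq), EtOH–THF, rt
Reagents that add atoms: none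
Why: Claisen–Schmidt condensation: the methyl ketone enolate adds to the non-enolisable aldehyde and E1cB dehydration gives the conjugated enone in its thermodynamically favoured E geometry.

Step 4
Reactants: 5 (E)-1-[2,4-bis(benzyloxy)-6-hydroxyphenyl]-3-[2-(benzyloxy)-5-bromophenyl]prop-2-en-1-one
Product: 7 5,7-bis(benzyloxy)-3-[2-(benzyloxy)-5-bromophenyl]-4H-chromen-4-one, via dimethyl acetal 6 (not isolated)
Conditions: Tl(NO3)3·3H2O (1.1 equiv), MeOH–HC(OMe)3 (1:1), rt; then 10% aq HCl, MeOH–THF, 60 °C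
Reagents that add atoms: none
Why: Trivalent thallium activates the enone double bond, methanol adds at the benzylic β-carbon, and heterolysis of the weak Cα–Tl bond (releasing monovalent thallium) is assisted by ring B, which bridges as a phenonium ion and ends on the α-carbon while the β-carbon, now an oxocarbenium ion, takes a second methanol to give acetal 6. Aqueous HCl then ionises the acetal, the 2'-hydroxyl attacks the oxocarbenium carbon in a 6-exo-trig closure (O1–C2 of ring E), and loss of the second methanol gives the aromatic pyranone. The closest known reaction type is the Tl(NO3)3 oxidative rearrangement of 2'-hydroxychalcones to isoflavones, the laboratory counterpart of the biosynthetic isoflavone aryl shift. No stereocentre remains, since the only sp3 centre of 6 becomes the sp2 carbon C3. The step needs aryl migration to outrun methoxylation without shift, aurone formation and oxidation of the electron-rich ring D; the ortho benzyloxy group makes ring B a good bridging group (the bromine meta to the migrating carbon deactivates only mildly) and the orthoformate keeps the medium anhydrous. Only the β-aryl group can shift and it migrates through its ipso carbon, so the new C3–C3' bond must lie ortho to the benzyloxy oxygen and meta to bromine.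

Step 5
Reactants: 8 1-(benzyloxy)-4-bromobenzene
Product: 9 [4-(benzyloxy)phenyl]magnesium bromide (THF solution, titrated and used directly)
Conditions: Mg turnings, I2 (cat.), THF, reflux
Reagents that add atoms: magnesium, [Mg]
Why: Grignard formation by insertion of magnesium into the aryl C–Br bond, to which the benzyl aryl ether is inert.

Step 6
Reactants: 7 5,7-bis(benzyloxy)-3-[2-(benzyloxy)-5-bromophenyl]-4H-chromen-4-one; 9 [4-(benzyloxy)phenyl]magnesium bromide
Product: 12 5,7-bis(benzyloxy)-3-[2-(benzyloxy)-5-bromophenyl]-2-[4-(benzyloxy)phenyl]-4H-chromen-4-one, via silyloxybenzopyrylium triflate 10 (not isolated), via silyl enol ether 11 (not isolated)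
Conditions: TBSOTf (1.1 equiv), CH2Cl2, rt; then 9 (1.5 equiv), CuBr·SMe2 (20 mol %), THF, −78 → −40 °C; aq NaHCO3 work-up; crude, DDQ (1.2 equiv), 1,4-dioxane, rt
Reagents that add atoms: none
Why: Silyl-triflate-promoted conjugate addition to a chromone followed by DDQ dehydrogenation of the silyl enol ether: O-silylation of the C4 carbonyl gives a benzopyrylium ion whose only unsubstituted electrophilic carbon is C2, the aryl copper species formed from the Grignard reagent and the monovalent copper catalyst adds there, and DDQ abstracts the C2 hydride so that loss of the silyl group restores the pyranone.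

Step 7
Reactants: 12 5,7-bis(benzyloxy)-3-[2-(benzyloxy)-5-bromophenyl]-2-[4-(benzyloxy)phenyl]-4H-chromen-4-one
Product: 13 4-(benzyloxy)-3-{5,7-bis(benzyloxy)-2-[4-(benzyloxy)phenyl]-4-oxo-4H-chromen-3-yl}benzaldehyde
Conditions: Pd(OAc)2 (1 mol %), n-BuP(1-Ad)2 (3 mol %), TMEDA, CO/H2 (1:1, 5 bar), PhMe, 100 °C
Reagents that add atoms: carbon monoxide, [C-]#[O+]
Why: Palladium-catalysed reductive carbonylation (formylation) of an aryl bromide: zerovalent palladium inserts into the C–Br bond, CO inserts, and H2 cleaves the acyl palladium with TMEDA taking up HBr, while benzyl ethers and the tetrasubstituted chromone double bond are untouched by the homogeneous CO-saturated catalyst.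

Step 8
Reactants: 14 1-(2,6-dihydroxy-4-methoxyphenyl)ethan-1-one
Product: 15 1-[2-(benzyloxy)-6-hydroxy-4-methoxyphenyl]ethan-1-one
Conditions: BnBr (1.05 equiv), K2CO3, acetone, reflux
Reagents that add atoms: benzyl bromide, BrCc1ccccc1
Why: Williamson ether synthesis on a symmetrical ketone whose two hydroxyls are equivalent, so only one mono-ether can form, and the remaining hydroxyl is chelated to the carbonyl and resists a second alkylation.

Step 9
Reactants: 13 4-(benzyloxy)-3-{5,7-bis(benzyloxy)-2-[4-(benzyloxy)phenyl]-4-oxo-4H-chromen-3-yl}benzaldehyde; 15 1-[2-(benzyloxy)-6-hydroxy-4-methoxyphenyl]ethan-1-one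
Product: 16 (E)-1-[2-(benzyloxy)-6-hydroxy-4-methoxyphenyl]-3-(4-(benzyloxy)-3-{5,7-bis(benzyloxy)-2-[4-(benzyloxy)phenyl]-4-oxo-4H-chromen-3-yl}phenyl)prop-2-en-1-one
Conditions: KOH (50% aq), EtOH–THF, rt
Reagents that add atoms: none
Why: Claisen–Schmidt condensation giving the E-enone, with ring E expected to survive because its C2 is fully substituted and flanked by two aryl groups, which slows hydroxide addition at room temperature.

Step 10
Reactants: 16 (E)-1-[2-(benzyloxy)-6-hydroxy-4-methoxyphenyl]-3-(4-(benzyloxy)-3-{5,7-bis(benzyloxy)-2-[4-(benzyloxy)phenyl]-4-oxo-4H-chromen-3-yl}phenyl)prop-2-en-1-one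
Product: 17 5-(benzyloxy)-2-(4-(benzyloxy)-3-{5,7-bis(benzyloxy)-2-[4-(benzyloxy)phenyl]-4-oxo-4H-chromen-3-yl}phenyl)-7-methoxy-4H-chromen-4-one
Conditions: I2 (10 mol %), DMSO, 130 °C
Reagents that add atoms: none
Why: I2/DMSO oxidative cyclisation of a 2'-hydroxychalcone to a flavone: 6-endo-trig oxa-Michael closure of ring C, α-iodination and loss of HI, with DMSO reoxidising HI to I2.

Step 11
Reactants: 17 5-(benzyloxy)-2-(4-(benzyloxy)-3-{5,7-bis(benzyloxy)-2-[4-(benzyloxy)phenyl]-4-oxo-4H-chromen-3-yl}phenyl)-7-methoxy-4H-chromen-4-one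
Product: 18 5,7-dihydroxy-3-[2-hydroxy-5-(5-hydroxy-7-methoxy-4-oxo-4H-chromen-2-yl)phenyl]-2-(4-hydroxyphenyl)-4H-chromen-4-one
Conditions: H2 (1 atm), 10% Pd/C, THF–MeOH, rt
Reagents that add atoms: none
Why: Catalytic hydrogenolysis of the five benzyl aryl ethers, under which the aryl methyl ether and the conjugated pyranone double bonds should not be reduced at atmospheric pressure.

**Compound list**

1 | 1-(2,4,6-trihydroxyphenyl)ethan-1-one (2',4',6'-trihydroxyacetophenone) | CC(=O)c1c(O)cc(O)cc1O | starting material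
2 | 1-[2,4-bis(benzyloxy)-6-hydroxyphenyl]ethan-1-one | CC(=O)c1c(O)cc(OCc2ccccc2)cc1OCc1ccccc1 | intermediate
3 | 5-bromo-2-hydroxybenzaldehyde (5-bromosalicylaldehyde) | O=Cc1cc(Br)ccc1O | starting material
4 | 2-(benzyloxy)-5-bromobenzaldehyde | O=Cc1cc(Br)ccc1OCc1ccccc1 | intermediate
5 | (E)-1-[2,4-bis(benzyloxy)-6-hydroxyphenyl]-3-[2-(benzyloxy)-5-bromophenyl]prop-2-en-1-one | O=C(/C=C/c1cc(Br)ccc1OCc1ccccc1)c1c(O)cc(OCc2ccccc2)cc1OCc1ccccc1 | intermediate
6 | 1-[2,4-bis(benzyloxy)-6-hydroxyphenyl]-2-[2-(benzyloxy)-5-bromophenyl]-3,3-dimethoxypropan-1-one (racemic) | COC(OC)C(c1cc(Br)ccc1OCc1ccccc1)C(=O)c1c(O)cc(OCc2ccccc2)cc1OCc1ccccc1 | intermediate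
7 | 5,7-bis(benzyloxy)-3-[2-(benzyloxy)-5-bromophenyl]-4H-chromen-4-one | O=c1c(-c2cc(Br)ccc2OCc2ccccc2)coc2cc(OCc3ccccc3)cc(OCc3ccccc3)c12 | intermediate
8 | 1-(benzyloxy)-4-bromobenzene | Brc1ccc(OCc2ccccc2)cc1 | starting material
9 | [4-(benzyloxy)phenyl]magnesium bromide | Br[Mg]c1ccc(OCc2ccccc2)cc1 | intermediate
10 | 5,7-bis(benzyloxy)-3-[2-(benzyloxy)-5-bromophenyl]-4-[(tert-butyldimethylsilyl)oxy]chromenylium trifluoromethanesulfonate | CC(C)(C)[Si](C)(C)Oc1c(-c2cc(Br)ccc2OCc2ccccc2)c[o+]c2cc(OCc3ccccc3)cc(OCc3ccccc3)c12.[O-]S(=O)(=O)C(F)(F)F | intermediate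
11 | {[5,7-bis(benzyloxy)-3-[2-(benzyloxy)-5-bromophenyl]-2-[4-(benzyloxy)phenyl]-2H-chromen-4-yl]oxy}(tert-butyl)dimethylsilane (racemic) | CC(C)(C)[Si](C)(C)OC1=C(c2cc(Br)ccc2OCc2ccccc2)C(c2ccc(OCc3ccccc3)cc2)Oc2cc(OCc3ccccc3)cc(OCc3ccccc3)c21 | intermediate
12 | 5,7-bis(benzyloxy)-3-[2-(benzyloxy)-5-bromophenyl]-2-[4-(benzyloxy)phenyl]-4H-chromen-4-one | O=c1c(-c2cc(Br)ccc2OCc2ccccc2)c(-c2ccc(OCc3ccccc3)cc2)oc2cc(OCc3ccccc3)cc(OCc3ccccc3)c12 | intermediate
13 | 4-(benzyloxy)-3-{5,7-bis(benzyloxy)-2-[4-(benzyloxy)phenyl]-4-oxo-4H-chromen-3-yl}benzaldehyde | O=Cc1ccc(OCc2ccccc2)c(-c2c(-c3ccc(OCc4ccccc4)cc3)oc3cc(OCc4ccccc4)cc(OCc4ccccc4)c3c2=O)c1 | intermediate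
14 | 1-(2,6-dihydroxy-4-methoxyphenyl)ethan-1-one (2',6'-dihydroxy-4'-methoxyacetophenone) | CC(=O)c1c(O)cc(OC)cc1O | starting material
15 | 1-[2-(benzyloxy)-6-hydroxy-4-methoxyphenyl]ethan-1-one | CC(=O)c1c(O)cc(OC)cc1OCc1ccccc1 | intermediate
16 | (E)-1-[2-(benzyloxy)-6-hydroxy-4-methoxyphenyl]-3-(4-(benzyloxy)-3-{5,7-bis(benzyloxy)-2-[4-(benzyloxy)phenyl]-4-oxo-4H-chromen-3-yl}phenyl)prop-2-en-1-one | COc1cc(O)c(C(=O)/C=C/c2ccc(OCc3ccccc3)c(-c3c(-c4ccc(OCc5ccccc5)cc4)oc4cc(OCc5ccccc5)cc(OCc5ccccc5)c4c3=O)c2)c(OCc2ccccc2)c1 | intermediate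
17 | 5-(benzyloxy)-2-(4-(benzyloxy)-3-{5,7-bis(benzyloxy)-2-[4-(benzyloxy)phenyl]-4-oxo-4H-chromen-3-yl}phenyl)-7-methoxy-4H-chromen-4-one | COc1cc(OCc2ccccc2)c2c(=O)cc(-c3ccc(OCc4ccccc4)c(-c4c(-c5ccc(OCc6ccccc6)cc5)oc5cc(OCc6ccccc6)cc(OCc6ccccc6)c5c4=O)c3)oc2c1 | intermediate
18 | 5,7-dihydroxy-3-[2-hydroxy-5-(5-hydroxy-7-methoxy-4-oxo-4H-chromen-2-yl)phenyl]-2-(4-hydroxyphenyl)-4H-chromen-4-one | COc1cc(O)c2c(=O)cc(-c3ccc(O)c(-c4c(-c5ccc(O)cc5)oc5cc(O)cc(O)c5c4=O)c3)oc2c1 | target

**Step count and risks**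

Total step count: 11. Longest linear sequence: 8 steps (steps 1, 3, 4, 6, 7, 9, 10, 11).

The three steps most likely to fail:

1. Step 6. Addition of the aryl nucleophile to C2 may be slow because the twisted ortho-substituted ring B shields the pyrylium ion, so that desilylation simply returns the isoflavone; attack at C4 or bromine–magnesium exchange on ring B may also compete. Fallback from 7, returning at 12: isoflavone 7 would be deprotonated at C2 with LiTMP in THF at −78 °C and the vinyllithium quenched with I2 to give 5,7-bis(benzyloxy)-3-[2-(benzyloxy)-5-bromophenyl]-2-iodo-4H-chromen-4-one F3. Suzuki–Miyaura coupling of F3 with bought 4-(benzyloxy)phenylboronic acid (Pd(PPh3)4, K2CO3, dioxane–water, 60 °C) should take place at the vinylogous acyl iodide well before the electron-rich aryl bromide and give 12.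

2. Step 4. The free 2'-hydroxyl may cyclise onto the thallated enone to give an aurone, methanol may add without aryl shift if the bromine-bearing ring bridges too slowly, and the electron-rich ring D may be oxidised or nitrated. Fallback from 2, returning at 7, which forms the C3–C3' bond by cross-coupling and makes steps 2 and 3 unnecessary: ketone 2 would be condensed with N,N-dimethylformamide dimethyl acetal (PhMe, 90 °C) to the enaminone (E)-1-[2,4-bis(benzyloxy)-6-hydroxyphenyl]-3-(dimethylamino)prop-2-en-1-one F1. I2 in MeOH would cyclise and iodinate F1 to 5,7-bis(benzyloxy)-3-iodo-4H-chromen-4-one F2. Suzuki–Miyaura coupling of F2 with bought [2-(benzyloxy)-5-bromophenyl]boronic acid (Pd(PPh3)4, K2CO3, DME–water, 50 °C), in which the iodide reacts before either bromide, would give 7.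

3. Step 9. Hydroxide may add to C2 of ring E and open the pyranone, or the condensation of the hindered partners may stall and revert by retro-aldol. Fallback from 13, returning at 17 and bypassing chalcone 16 and step 10: aldehyde 13 would be oxidised (NaClO2, NaH2PO4, 2-methyl-2-butene, t-BuOH–THF–water) to 4-(benzyloxy)-3-{5,7-bis(benzyloxy)-2-[4-(benzyloxy)phenyl]-4-oxo-4H-chromen-3-yl}benzoic acid F4. Esterification of F4 with phenol 15 (EDC·HCl, DMAP, CH2Cl2) would give 2-acetyl-3-(benzyloxy)-5-methoxyphenyl 4-(benzyloxy)-3-{5,7-bis(benzyloxy)-2-[4-(benzyloxy)phenyl]-4-oxo-4H-chromen-3-yl}benzoate F5. A Baker–Venkataraman acyl shift with the non-nucleophilic base LiHMDS (THF, −78 °C → rt) would give 1-[2-(benzyloxy)-6-hydroxy-4-methoxyphenyl]-3-(4-(benzyloxy)-3-{5,7-bis(benzyloxy)-2-[4-(benzyloxy)phenyl]-4-oxo-4H-chromen-3-yl}phenyl)propane-1,3-dione F6, and cyclodehydration of F6 (p-TsOH, PhMe, 80 °C) would close ring C to give 17.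

**Further compounds**

F1 | step 4 | (E)-1-[2,4-bis(benzyloxy)-6-hydroxyphenyl]-3-(dimethylamino)prop-2-en-1-one | CN(C)/C=C/C(=O)c1c(O)cc(OCc2ccccc2)cc1OCc1ccccc1
F2 | step 4 | 5,7-bis(benzyloxy)-3-iodo-4H-chromen-4-one | O=c1c(I)coc2cc(OCc3ccccc3)cc(OCc3ccccc3)c12
F3 | step 6 | 5,7-bis(benzyloxy)-3-[2-(benzyloxy)-5-bromophenyl]-2-iodo-4H-chromen-4-one | O=c1c(-c2cc(Br)ccc2OCc2ccccc2)c(I)oc2cc(OCc3ccccc3)cc(OCc3ccccc3)c12
F4 | step 9 | 4-(benzyloxy)-3-{5,7-bis(benzyloxy)-2-[4-(benzyloxy)phenyl]-4-oxo-4H-chromen-3-yl}benzoic acid | OC(=O)c1ccc(OCc2ccccc2)c(-c2c(-c3ccc(OCc4ccccc4)cc3)oc3cc(OCc4ccccc4)cc(OCc4ccccc4)c3c2=O)c1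
F5 | step 9 | 2-acetyl-3-(benzyloxy)-5-methoxyphenyl 4-(benzyloxy)-3-{5,7-bis(benzyloxy)-2-[4-(benzyloxy)phenyl]-4-oxo-4H-chromen-3-yl}benzoate | CC(=O)c1c(OC(=O)c2ccc(OCc3ccccc3)c(-c3c(-c4ccc(OCc5ccccc5)cc4)oc4cc(OCc5ccccc5)cc(OCc5ccccc5)c4c3=O)c2)cc(OC)cc1OCc1ccccc1
F6 | step 9 | 1-[2-(benzyloxy)-6-hydroxy-4-methoxyphenyl]-3-(4-(benzyloxy)-3-{5,7-bis(benzyloxy)-2-[4-(benzyloxy)phenyl]-4-oxo-4H-chromen-3-yl}phenyl)propane-1,3-dione | COc1cc(O)c(C(=O)CC(=O)c2ccc(OCc3ccccc3)c(-c3c(-c4ccc(OCc5ccccc5)cc4)oc4cc(OCc5ccccc5)cc(OCc5ccccc5)c4c3=O)c2)c(OCc2ccccc2)c1
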